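Readings and results are simulated on assumed constants; scatter was added.

Count turnovers first: how many times can the gas supply convert the whole charge in the time allowed?

common to all: gas phase 41 mM (held)

| flask | starting material | remark | time |
|---|---|---|---|
| Monday's | 0.56 M | run made earlier |  |
| Wednesday's | 3 M | run made earlier |  |
| maple | 0.40 M |  | 5.0 h |
| cedar | 0.60 M |  | 5.0 h |
| oak | 1.0 M |  | 5.0 h |
| larch | 1.5 M |  | 5.0 h |
| elm | 2.5 M |  | 5.0 h |

- Monday's (time / h: target / %): 0.333: 10.3; 0.667: 19.6; 1.00: 29.4; 1.33: 38.6; 2.00: 55.3; 2.50: 66.3
- Wednesday's (time / h: target / %): 0.200: 1.0; 0.333: 2.3; 0.500: 2.3; 0.667: 3.5; 1.00: 4.4; 1.50: 5.9; 2.50: 8.1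

(standard deviation of a reading: 0.5 percentage points)

- at the start none of the gas phase is in solution
- "hardly changes" means that all values lie within two and a half points (for a concentration: within two and a half percent of the largest)

* amount of target at the end, in percent of the starting material charged for maple, cedar, oak, larch, elm, in this order
* how the row runs (rises, then falls / rises all the way / falls, then rises / falls all the way / hardly changes)

Read the first points. Monday's first reading gives 0.173 M h⁻¹ of target at c(starting material) = 0.56 M. Wednesday's second reading gives 0.207 M h⁻¹ at 3 M, but that reading carries a scatter of 0.5 percentage points. So the early rate barely answers to the charge. Treat the gas supply as the rate-limiting step, with one gas per target, and take Monday's value as the supply.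

Multiply by 5.0 h: on this estimate 0.866 M of gas enters, the gas budget. Divide it by c(starting material) for the turnover count: 2.17 for maple, 1.44 for cedar, 0.866 for oak, 0.577 for larch and 0.346 for elm. A count below one is my estimated ceiling on the target fraction, so my row falls from oak onwards.

But Wednesday's run holds 0.243 M of target at 2.50 h, less than the 0.432 M budgeted. So expect high charges to end below their ceilings.

The forecast gives 99 %, 98 %, 66 %, 38 % and 17 %, a row that falls all the way, on the ground that “Something dependent on starting material is therefore killing the rate”. My reckoning keeps the supply running instead.

The flask gives 80.9 %, 76.4 %, 63.6 %, 38.9 % and 16.6 %, and the row falls all the way.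

    gas phase ⇌ dissolved gas, rate k1*(csat - [dissolved gas]) (kL = 4.70 h⁻¹)
    starting material + dissolved gas → target (k = 140 M⁻¹ h⁻¹)
    starting material + target → side product (k = 0.240 M⁻¹ h⁻¹)
    target ⇌ isomer of the product (K = 1.70, k = 0.0370 h⁻¹)

Maple, with a count of 2.17, ends with 0 % starting material, and at 1.23 h its target is made, each step taken net, 10.1 times faster than it is used up. Elm, with a count of 0.346, ends with 16.6 % target, 38.8 % side product and 43 % of its starting material still there.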